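The benzo-fused γ-lactone is cut back to a furan and an alkyne. The benzene ring is assembled by joining C3a–C4 and C7–C7a in a [4+2] addition of 3,4-dimethoxyfuran to methyl 4-hydroxybut-2-ynoate; acid then turns the oxygen bridge into the C4 phenol while the C3 hydroxymethyl group acylates on the C1 ester and shuts the lactone ring, all in one operation. This exploits the fact that the C4 hydroxyl sits beside C3a and meta to C7a, the ring carbon that carries the carbonyl, with the C5 and C6 oxygens on neighbouring ring carbons. Chelation-guided C5 demethylation and Mitsunobu etherification with a terminally hydrated farnesyl diol finish the molecule.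

Key step: step 5

Remark on numbering: atom numbers are those of the 2-benzofuran-1(3H)-one skeleton (C1 carbonyl, O2, C3 methylene, C3a, C4 to C7, C7a).
Assumption: methyl 4-hydroxybut-2-ynoate 7 is taken as a catalogue compound, so no separate preparation is spent on it.
Remark on stereochemistry: the target has no stereocenter; its two E alkenes come unchanged from 12, and 8, 13 and 14 are racemic.

Step 1
Reactants: 1 dimethyl diglycolate; 2 dimethyl oxalate
Product: 3 dimethyl 3,4-dihydroxyfuran-2,5-dicarboxylate
Conditions: NaOMe, MeOH, reflux; then aq HCl
Reagents that add atoms: none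
Why: A double Claisen condensation of the two activated methylene groups of 1 onto the two ester carbonyls of 2 closes the five-membered ring, and the resulting diketone rests as the aromatic dihydroxyfuran, whose disodium salt drives the equilibrium.

Step 2
Reactants: 3 dimethyl 3,4-dihydroxyfuran-2,5-dicarboxylate
Product: 4 dimethyl 3,4-dimethoxyfuran-2,5-dicarboxylate
Conditions: Me2SO4, K2CO3, acetone, reflux
Reagents that add atoms: dimethyl sulfate, COS(=O)(=O)OC
Why: Williamson-type O-methylation of the two acidic enolic hydroxyls with a hard electrophile should go on oxygen, since C-alkylation would destroy the furan aromaticity.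

Step 3
Reactants: 4 dimethyl 3,4-dimethoxyfuran-2,5-dicarboxylate
Product: 5 3,4-dimethoxyfuran-2,5-dicarboxylic acid
Conditions: NaOH, H2O/MeOH, reflux; then aq HCl
Reagents that add atoms: sodium hydroxide, [Na+].[OH-] (oxygen of each new carboxyl OH)
Why: Ordinary ester saponification by acyl substitution, which the methyl ethers and the furan ring tolerate, followed by acidification to the diacid.

Step 4
Reactants: 5 3,4-dimethoxyfuran-2,5-dicarboxylic acid
Product: 6 3,4-dimethoxyfuran
Conditions: Cu powder (cat.), quinoline, 200 °C, product distilled out
Reagents that add atoms: none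
Why: Copper-mediated thermal protodecarboxylation of furan-2-carboxylic acids in quinoline is a standard route to free α-positions, and distilling the volatile furan as it forms protects it from the hot medium.

Step 5
Reactants: 6 3,4-dimethoxyfuran; 7 methyl 4-hydroxybut-2-ynoate
Product: 10 4-hydroxy-5,6-dimethoxy-2-benzofuran-1(3H)-one, via oxanorbornadiene cycloadduct 8 (not isolated), via phenolic hydroxy ester 9 (not isolated)
Conditions: toluene, 80 °C (sealed tube); then BF3·OEt2 (0.3 equiv), CH2Cl2, 0 °C to rt
Reagents that add atoms: none
Why: The electron-rich diene 6 and the electron-poor alkyne 7 should combine in a normal-demand [4+2] cycloaddition to 8, after which BF3 bound to the bridging oxygen ionises the C7–O bond to a pentadienyl cation that loses the C4 proton and leaves the oxygen on C4 as the phenol of 9. The closest known reaction type is the Diels–Alder reaction of furans with acetylenic esters followed by acid-induced isomerisation of the 7-oxanorbornadiene to a meta-hydroxybenzoate. The carbocycle closes by intermolecular cycloaddition (C3a–C4 and C7–C7a) and becomes aromatic on bridge opening, and the lactone closes by 5-exo-trig addition–elimination of the C3 hydroxyl on the C1 ester with loss of methanol; the hydroxyl is left unprotected so that this needs no separate deprotection. No stereocenter has to be controlled, because both bridgehead centres of racemic 8 become sp2. The only selectivity needed is the direction of bridge opening: a methoxy group stabilises either cation, but cleavage at C4 would place positive charge on the ester-bearing C7a, so ionisation at C7 is expected. The furan is symmetric, so the orientation of the cycloaddition cannot give a second constitutional isomer.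

Step 6
Reactants: 10 4-hydroxy-5,6-dimethoxy-2-benzofuran-1(3H)-one
Product: 11 4,5-dihydroxy-6-methoxy-2-benzofuran-1(3H)-one
Conditions: AlCl3 (1.2 equiv), pyridine, CH2Cl2, reflux; then aq HCl
Reagents that add atoms: none
Why: In this chelation-directed Lewis-acid ether cleavage the C4 phenoxide binds aluminium and thereby activates only the neighbouring C5 methoxy group (flanked on both sides and para to the lactone carbonyl) for demethylation by pyridine, and the aluminium catecholate that results should shield the C6 ether.

Step 7
Reactants: 12 (2E,6E)-farnesyl acetate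
Product: 13 (2E,6E)-10-bromo-11-hydroxy-3,7,11-trimethyldodeca-2,6-dien-1-yl acetate (racemic)
Conditions: NBS, THF/H2O, 0 °C
Reagents that add atoms: N-bromosuccinimide, O=C1CCC(=O)N1Br; water, O
Why: Electrophilic bromohydrin formation in a water-rich medium should pick the exposed terminal trisubstituted alkene (the C2 alkene is deactivated by the allylic acetate), with water opening the bromonium ion at the tertiary carbon; the C10 stereocenter is formed racemic and is removed in step 9.

Step 8
Reactants: 13 (2E,6E)-10-bromo-11-hydroxy-3,7,11-trimethyldodeca-2,6-dien-1-yl acetate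
Product: 14 (2E,6E)-9-(3,3-dimethyloxiran-2-yl)-3,7-dimethylnona-2,6-dien-1-ol (racemic 10,11-epoxyfarnesol)
Conditions: K2CO3, MeOH, rt
Reagents that add atoms: none
Why: Intramolecular Williamson etherification of the bromohydrin alkoxide closes the epoxide while the same basic methanol removes the acetate by transesterification.

Step 9
Reactants: 14 (2E,6E)-9-(3,3-dimethyloxiran-2-yl)-3,7-dimethylnona-2,6-dien-1-ol
Product: 15 (2E,6E)-3,7,11-trimethyldodeca-2,6-diene-1,11-diol
Conditions: LiAlH4, THF, 0 °C to reflux; then H2O
Reagents that add atoms: none
Why: Reductive epoxide opening by LiAlH4 is an SN2 attack of hydride at the less substituted carbon C10, which leaves the tertiary C11 alcohol and erases the C10 stereocenter, while the isolated alkenes and the allylic alkoxide are inert.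

Step 10
Reactants: 11 4,5-dihydroxy-6-methoxy-2-benzofuran-1(3H)-one; 15 (2E,6E)-3,7,11-trimethyldodeca-2,6-diene-1,11-diol
Product: 16 farnesylemefuranone E, 4-hydroxy-5-{[(2E,6E)-11-hydroxy-3,7,11-trimethyldodeca-2,6-dien-1-yl]oxy}-6-methoxy-2-benzofuran-1(3H)-one
Conditions: PPh3, DIAD (added slowly), THF, 0 °C to rt
Reagents that add atoms: none
Why: In this Mitsunobu etherification the C5 hydroxyl, para to the lactone carbonyl, is the more acidic phenol and should be the one ionised, only the primary allylic alcohol of 15 can form the oxyphosphonium salt (the tertiary one cannot), and direct displacement at the allylic CH2 leaves both E alkenes untouched.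

Compound list
1 | dimethyl diglycolate (dimethyl 2,2'-oxydiacetate) | COC(=O)COCC(=O)OC | starting material
2 | dimethyl oxalate | COC(=O)C(=O)OC | starting material
3 | dimethyl 3,4-dihydroxyfuran-2,5-dicarboxylate | COC(=O)c1oc(C(=O)OC)c(O)c1O | intermediate
4 | dimethyl 3,4-dimethoxyfuran-2,5-dicarboxylate | COC(=O)c1oc(C(=O)OC)c(OC)c1OC | intermediate
5 | 3,4-dimethoxyfuran-2,5-dicarboxylic acid | COc1c(C(=O)O)oc(C(=O)O)c1OC | intermediate
6 | 3,4-dimethoxyfuran | COc1cocc1OC | intermediate
7 | methyl 4-hydroxybut-2-ynoate | COC(=O)C#CCO | starting material
8 | methyl 3-(hydroxymethyl)-5,6-dimethoxy-7-oxabicyclo[2.2.1]hepta-2,5-diene-2-carboxylate (racemic, not isolated) | COC(=O)C1=C(CO)C2OC1C(OC)=C2OC | intermediate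
9 | methyl 3-hydroxy-2-(hydroxymethyl)-4,5-dimethoxybenzoate (not isolated) | COC(=O)c1cc(OC)c(OC)c(O)c1CO | intermediate
10 | 4-hydroxy-5,6-dimethoxy-2-benzofuran-1(3H)-one | COc1cc2c(c(O)c1OC)COC2=O | intermediate
11 | 4,5-dihydroxy-6-methoxy-2-benzofuran-1(3H)-one | COc1cc2c(c(O)c1O)COC2=O | intermediate
12 | (2E,6E)-farnesyl acetate | CC(=O)OC/C=C(\C)CC/C=C(\C)CCC=C(C)C | starting material
13 | (2E,6E)-10-bromo-11-hydroxy-3,7,11-trimethyldodeca-2,6-dien-1-yl acetate (racemic) | CC(=O)OC/C=C(\C)CC/C=C(\C)CCC(Br)C(C)(C)O | intermediate
14 | (2E,6E)-9-(3,3-dimethyloxiran-2-yl)-3,7-dimethylnona-2,6-dien-1-ol (racemic) | OC/C=C(\C)CC/C=C(\C)CCC1OC1(C)C | intermediate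
15 | (2E,6E)-3,7,11-trimethyldodeca-2,6-diene-1,11-diol | OC/C=C(\C)CC/C=C(\C)CCCC(C)(C)O | intermediate
16 | farnesylemefuranone E | COc1cc2c(c(O)c1OC/C=C(\C)CC/C=C(\C)CCCC(C)(C)O)COC2=O | target

Total step count: 10.
Longest linear sequence: 7 steps (steps 1 to 6 and step 10).

Steps most likely to fail

Step 5. The cycloaddition of the singly activated alkyne may be slower than cycloreversion or thermal loss of the sensitive furan, or the bridge may ionise toward the other bridgehead so that the oxygen stays on C7. The fallback sets out from 6 and changes the dienophile to the more reactive, symmetric dimethyl but-2-ynedioate (toluene, rt to 50 °C). This should give dimethyl 5,6-dimethoxy-7-oxabicyclo[2.2.1]hepta-2,5-diene-2,3-dicarboxylate F1, for which both directions of bridge opening lead to the same phenol. BF3·OEt2 should isomerise it to dimethyl 3-hydroxy-4,5-dimethoxyphthalate F2. The two esters are then told apart through the phenol. LiOH in THF/H2O should hydrolyse only the ester remote from the phenoxide, because the other is flanked on both sides and deactivated by the ortho oxyanion, giving 3-hydroxy-4,5-dimethoxy-2-(methoxycarbonyl)benzoic acid F3. LiBH4 in refluxing THF reduces the remaining ester but not the carboxylate to 3-hydroxy-2-(hydroxymethyl)-4,5-dimethoxybenzoic acid F4. This lactonises on acidic work-up and comes back to the route at 10.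

Step 10. Etherification may occur at the C4 oxygen or at both oxygens, the catechol may be tied up by the phosphorus reagent as a cyclic phosphorane, or the allylic alcohol may be displaced with allylic transposition. The fallback sets out from 15 and replaces the redox condensation by a phenoxide alkylation. An Appel reaction (CBr4, PPh3, CH2Cl2, −20 °C) at the primary allylic hydroxyl gives (6E,10E)-12-bromo-2,6,10-trimethyldodeca-6,10-dien-2-ol F5. Compound 11 is then alkylated with F5 using NaHCO3 in DMF at 40 °C, a base weak enough to ionise only the more acidic C5 hydroxyl. This comes back to the route at 16.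

Step 6. Ether cleavage may run on to the C6 methoxy group or stall on the aluminium complex. The fallback sets out from 10 and replaces Lewis-acid cleavage by oxidative demethylation. 2-Iodoxybenzoic acid (DMF, rt) delivers oxygen to the methoxy-bearing ortho carbon C5 and expels methanol, giving the ortho-quinone 6-methoxy-2-benzofuran-1,4,5(3H)-trione F6. Aqueous Na2S2O4 reduces it in the same flask, and the sequence comes back to the route at 11.

Further compounds
F1 | step 5 | dimethyl 5,6-dimethoxy-7-oxabicyclo[2.2.1]hepta-2,5-diene-2,3-dicarboxylate | COC(=O)C1=C(C(=O)OC)C2OC1C(OC)=C2OC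
F2 | step 5 | dimethyl 3-hydroxy-4,5-dimethoxyphthalate | COC(=O)c1cc(OC)c(OC)c(O)c1C(=O)OC
F3 | step 5 | 3-hydroxy-4,5-dimethoxy-2-(methoxycarbonyl)benzoic acid | OC(=O)c1cc(OC)c(OC)c(O)c1C(=O)OC
F4 | step 5 | 3-hydroxy-2-(hydroxymethyl)-4,5-dimethoxybenzoic acid | OC(=O)c1cc(OC)c(OC)c(O)c1CO
F5 | step 10 | (6E,10E)-12-bromo-2,6,10-trimethyldodeca-6,10-dien-2-ol | BrC/C=C(\C)CC/C=C(\C)CCCC(C)(C)O
F6 | step 6 | 6-methoxy-2-benzofuran-1,4,5(3H)-trione | COC1=CC2=C(COC2=O)C(=O)C1=O
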